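**Retrosynthetic overview**
1. Target 19 ⇒ keto-diol 16. Both tetrahydrofuran rings of the spiroketal close last, by a catalyst-controlled dehydrative spiroketalisation that sets the spiro centre.
2. 16 ⇒ cross-conjugated bis(anilinooxy) dienone 15 by one global hydrogenation (three C=C, two N–O).
3. 15 ⇒ two L-proline α-aminoxylation/Horner–Wadsworth–Emmons sequences around bisphosphonate 11, with propanal (sets C7) and aldehyde 9 (sets C2).
4. 9 ⇒ cross-metathesis of (R)-3-allylphthalide 7 with hept-6-enal.
5. 7 ⇒ chiral phosphoric acid allylboration of bromoaldehyde 1 (sets C3), then Br/Li exchange–carboxylation–lactonisation. The phthalide ring is formed first, the spiroketal rings last.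

Assumption: 1, 8 and 11 are taken as catalogue chemicals, and the thermodynamic ratio of the two spiro epimers of the (2R,7R) spiroketal is taken as about 1:1.

The target is the (3R)-phthalide carrying the (2R,5S,7R) spiroketal, which is the E,E isomer (each ring substituent trans to the oxygen of the other ring).

**Step 1**
Reactants: 1 2-bromo-3,5-dimethoxybenzaldehyde; 2 2-allyl-4,4,5,5-tetramethyl-1,3,2-dioxaborolane
Product: 4 (1R)-1-(2-bromo-3,5-dimethoxyphenyl)but-3-en-1-ol, via boronate ester 3 (not isolated)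
Conditions: (R)-TRIP [(R)-3,3'-bis(2,4,6-triisopropylphenyl)-1,1'-binaphthyl-2,2'-diyl hydrogen phosphate] (5 mol%), toluene, −30 °C; aq. NaHCO3
Reagents that add atoms: none
Why: Chiral phosphoric acid-catalysed allylboration; the acid hydrogen-bonds the boronate oxygen in a closed chair transition state and (R)-TRIP directs allyl to the Re face of the aldehyde, setting the (R) carbinol that becomes phthalide C3.

**Step 2**
Reactants: 4 (1R)-1-(2-bromo-3,5-dimethoxyphenyl)but-3-en-1-ol
Product: 7 (3R)-3-allyl-5,7-dimethoxy-2-benzofuran-1(3H)-one, via dilithio alkoxide 5 (not isolated), via hydroxy acid 6 (not isolated)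
Conditions: n-BuLi (2.2 equiv), THF, −78 °C; CO2, −78 to 0 °C; 2 M HCl, rt
Reagents that add atoms: carbon dioxide, O=C=O
Why: Bromine–lithium exchange on the lithium alkoxide, carboxylation of the aryllithium and acid-driven lactonisation of the γ-hydroxy acid close the phthalide ring; the benzylic stereocentre is not touched, and the cold quench avoids carbolithiation of the alkene.

**Step 3**
Reactants: 7 (3R)-3-allyl-5,7-dimethoxy-2-benzofuran-1(3H)-one; 8 hept-6-enal
Product: 9 8-[(1R)-4,6-dimethoxy-3-oxo-1,3-dihydro-2-benzofuran-1-yl]oct-6-enal (E/Z mixture)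
Conditions: 8 (3 equiv), second-generation Hoveyda–Grubbs catalyst RuCl2(H2IMes)(=CH-C6H4-2-OiPr) (3 mol%), CH2Cl2, 40 °C
Reagents that add atoms: none
Why: Olefin cross-metathesis of two unhindered terminal alkenes, driven by loss of ethene and excess 8; alkene geometry does not matter because this bond is hydrogenated in step 6.

**Step 4**
Reactants: 10 propanal; 11 tetraethyl (2-oxopropane-1,3-diyl)bis(phosphonate)
Product: 13 diethyl [(3E,5R)-5-(anilinooxy)-2-oxohex-3-en-1-yl]phosphonate, via aminoxy aldehyde 12 (not isolated)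
Conditions: 10 (1.2 equiv), PhNO (1.0 equiv), L-proline (20 mol%), MeCN, −20 °C; then 11 (2.5 equiv), LiCl, DBU, 0 °C
Reagents that add atoms: nitrosobenzene, O=Nc1ccccc1
Why: Proline enamine catalysis (α-aminoxylation), in which the carboxylic acid directs O-selective attack of nitrosobenzene on one enamine face to give the (R) aldehyde (future C7), trapped in the same flask by a Masamune–Roush Horner–Wadsworth–Emmons olefination; excess 11 keeps it to mono-olefination with E geometry.

**Step 5**
Reactants: 9 8-[(1R)-4,6-dimethoxy-3-oxo-1,3-dihydro-2-benzofuran-1-yl]oct-6-enal; 13 diethyl [(3E,5R)-5-(anilinooxy)-2-oxohex-3-en-1-yl]phosphonate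
Product: 15 (3R)-3-[(7R,8E,11E,13R)-7,13-bis(anilinooxy)-10-oxotetradeca-2,8,11-trien-1-yl]-5,7-dimethoxy-2-benzofuran-1(3H)-one, via aminoxy aldehyde 14 (not isolated)
Conditions: 9 (1.2 equiv), PhNO (1.2 equiv), L-proline (20 mol%), MeCN, −20 °C; then 13 (1.0 equiv), LiCl, DBU, 0 °C
Reagents that add atoms: nitrosobenzene, O=Nc1ccccc1
Why: A second L-proline α-aminoxylation sets the (R) centre that becomes spiroketal C2 under catalyst control (the remote phthalide centre has no influence), and the E-selective Horner–Wadsworth–Emmons reaction of ketophosphonate 13 completes the cross-conjugated dienone.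

**Step 6**
Reactants: 15 (3R)-3-[(7R,8E,11E,13R)-7,13-bis(anilinooxy)-10-oxotetradeca-2,8,11-trien-1-yl]-5,7-dimethoxy-2-benzofuran-1(3H)-one
Product: 16 (3R)-3-[(7R,13R)-7,13-dihydroxy-10-oxotetradecyl]-5,7-dimethoxy-2-benzofuran-1(3H)-one
Conditions: H2 (1 atm), 10% Pd/C, K2CO3, EtOAc, rt; filter; aniline removed on Et3N-deactivated SiO2; used at once
Reagents that add atoms: none
Why: Heterogeneous catalytic hydrogenation saturates the three C=C bonds and hydrogenolyses both N–O bonds in one operation without touching the carbinol centres, the ketone or the phthalide; the base buffer holds back acid-catalysed spiroketalisation so that the spiro centre is left for step 7.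

**Step 7**
Reactants: 16 (3R)-3-[(7R,13R)-7,13-dihydroxy-10-oxotetradecyl]-5,7-dimethoxy-2-benzofuran-1(3H)-one
Product: 19 (3R)-5,7-dimethoxy-3-{6-[(2R,5S,7R)-7-methyl-1,6-dioxaspiro[4.4]nonan-2-yl]hexyl}-2-benzofuran-1(3H)-one, via methyl-side lactol 17 (not isolated), via chain-side lactol 18 (not isolated)
Conditions: (S,S)-imidodiphosphoric acid built from two 3,3'-bis(2,4,6-triethylphenyl)-BINOL units (5 mol%), 5 Å molecular sieves, MTBE, −20 °C
Reagents that add atoms: none
Why: Proposed new method: a catalyst-controlled, dynamic kinetic dehydrative spiroketalisation of an acyclic γ,γ'-dihydroxy ketone. Keto-diol 16 interconverts without catalyst with lactols 17 and 18 (both anomers) by ring–chain tautomerism; the confined chiral Brønsted acid binds a lactol at two points (P–OH to the hemiketal hydroxyl, P=O to the remote hydroxyl), water leaves to the sieves, and the oxocarbenium/imidodiphosphate contact ion pair collapses inside the chiral pocket with C–O bond formation anti to the existing ring substituent, which gives the (5S) E,E spiro centre. The substrate itself has almost no facial bias, so the catalyst should decide the outcome; the product has no hydroxyl left for two-point binding and should not be re-ionised by this weak acid at −20 °C, so the kinetic ratio should persist. The closest known reactions are chiral phosphoric acid and confined imidodiphosphoric acid catalysed spiroketalisations of hydroxy enol ethers (which can give non-thermodynamic spiroketals) and chiral-acid-catalysed asymmetric acetalisation of carbonyl compounds with diols; the dehydrative entry from a keto-diol and control of a 2,7-disubstituted 1,6-dioxaspiro[4.4]nonane centre have not been shown.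

**Compound list**
1 | 2-bromo-3,5-dimethoxybenzaldehyde | COc1cc(OC)c(Br)c(C=O)c1 | starting material
2 | 2-allyl-4,4,5,5-tetramethyl-1,3,2-dioxaborolane (allylboronic acid pinacol ester) | C=CCB1OC(C)(C)C(C)(C)O1 | starting material
3 | 2-{[(1R)-1-(2-bromo-3,5-dimethoxyphenyl)but-3-en-1-yl]oxy}-4,4,5,5-tetramethyl-1,3,2-dioxaborolane | COc1cc(OC)c(Br)c(c1)[C@@H](CC=C)OB1OC(C)(C)C(C)(C)O1 | intermediate
4 | (1R)-1-(2-bromo-3,5-dimethoxyphenyl)but-3-en-1-ol | COc1cc(OC)c(Br)c(c1)[C@@H](CC=C)O | intermediate
5 | lithium (1R)-1-(2-lithio-3,5-dimethoxyphenyl)but-3-en-1-olate | COc1cc(OC)c([Li])c(c1)[C@@H](CC=C)O[Li] | intermediate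
6 | 2-[(1R)-1-hydroxybut-3-en-1-yl]-4,6-dimethoxybenzoic acid | COc1cc(OC)c(C(=O)O)c(c1)[C@@H](CC=C)O | intermediate
7 | (3R)-3-allyl-5,7-dimethoxy-2-benzofuran-1(3H)-one | COc1cc(OC)c2c(c1)[C@@H](CC=C)OC2=O | intermediate
8 | hept-6-enal | C=CCCCCC=O | starting material
9 | 8-[(1R)-4,6-dimethoxy-3-oxo-1,3-dihydro-2-benzofuran-1-yl]oct-6-enal (E/Z mixture) | COc1cc(OC)c2c(c1)[C@@H](CC=CCCCCC=O)OC2=O | intermediate
10 | propanal | CCC=O | starting material
11 | tetraethyl (2-oxopropane-1,3-diyl)bis(phosphonate) | CCOP(=O)(OCC)CC(=O)CP(=O)(OCC)OCC | starting material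
12 | (2R)-2-(anilinooxy)propanal | C[C@@H](ONc1ccccc1)C=O | intermediate
13 | diethyl [(3E,5R)-5-(anilinooxy)-2-oxohex-3-en-1-yl]phosphonate | C[C@@H](ONc1ccccc1)/C=C/C(=O)CP(=O)(OCC)OCC | intermediate
14 | (2R)-2-(anilinooxy)-8-[(1R)-4,6-dimethoxy-3-oxo-1,3-dihydro-2-benzofuran-1-yl]oct-6-enal | COc1cc(OC)c2c(c1)[C@@H](CC=CCCC[C@@H](ONc3ccccc3)C=O)OC2=O | intermediate
15 | (3R)-3-[(7R,8E,11E,13R)-7,13-bis(anilinooxy)-10-oxotetradeca-2,8,11-trien-1-yl]-5,7-dimethoxy-2-benzofuran-1(3H)-one | COc1cc(OC)c2c(c1)[C@@H](CC=CCCC[C@@H](ONc3ccccc3)/C=C/C(=O)/C=C/[C@@H](C)ONc4ccccc4)OC2=O | intermediate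
16 | (3R)-3-[(7R,13R)-7,13-dihydroxy-10-oxotetradecyl]-5,7-dimethoxy-2-benzofuran-1(3H)-one | COc1cc(OC)c2c(c1)[C@@H](CCCCCC[C@@H](O)CCC(=O)CC[C@@H](C)O)OC2=O | intermediate
17 | (3R)-3-{(7R)-7-hydroxy-9-[(5R)-2-hydroxy-5-methyloxolan-2-yl]nonyl}-5,7-dimethoxy-2-benzofuran-1(3H)-one (anomer mixture) | COc1cc(OC)c2c(c1)[C@@H](CCCCCC[C@@H](O)CCC3(O)CC[C@@H](C)O3)OC2=O | intermediate
18 | (3R)-3-{6-[(2R)-5-hydroxy-5-[(3R)-3-hydroxybutyl]oxolan-2-yl]hexyl}-5,7-dimethoxy-2-benzofuran-1(3H)-one (anomer mixture) | COc1cc(OC)c2c(c1)[C@@H](CCCCCC[C@@H]3CCC(O)(CC[C@@H](C)O)O3)OC2=O | intermediate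
19 | (3R)-5,7-dimethoxy-3-{6-[(2R,5S,7R)-7-methyl-1,6-dioxaspiro[4.4]nonan-2-yl]hexyl}-2-benzofuran-1(3H)-one | COc1cc(OC)c2c(c1)[C@@H](CCCCCC[C@@H]1CC[C@]3(CC[C@@H](C)O3)O1)OC2=O | target

**Step count and risk**
Total steps: 7. Longest linear sequence: 6 (steps 1, 2, 3, 5, 6, 7); step 4 is a one-step side branch.

The three steps most likely to fail:

Step 7 (the proposed new step). The dehydrative variant may not stay under kinetic control, or the catalyst may not discriminate the two faces, which would give close to the 1:1 thermodynamic mixture; the (R,R) catalyst would be tried first in case the (S,S) form is the mismatched one. The fallback uses known chemistry and sets out from 16: camphorsulfonic acid (10 mol%) in CH2Cl2 at room temperature gives the thermodynamic mixture of 19 and its spiro epimer, (3R)-5,7-dimethoxy-3-{6-[(2R,5R,7R)-7-methyl-1,6-dioxaspiro[4.4]nonan-2-yl]hexyl}-2-benzofuran-1(3H)-one F4. The two are separated by preparative HPLC, and recovered F4 is re-equilibrated with the same acid and recycled, so the fallback comes back to the route at 19.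

Step 5. The α-aminoxy aldehyde of the most valuable fragment is labile, and the γ-anilinooxy enone units can epimerise or fragment at the N–O bond under base. The fallback moves the fragment union from the olefination to a late metathesis; it sets out from 13 and does not need 9 or step 3. Cheap hept-6-enal 8, used in excess, is aminoxylated (L-proline, PhNO) to (2R)-2-(anilinooxy)hept-6-enal F1, which is olefinated in the same flask with 13 (LiCl, DBU) to give (2R,3E,6E,8R)-2,8-bis(anilinooxy)trideca-3,6,12-trien-5-one F2. Cross-metathesis of F2 with phthalide 7 (second-generation Hoveyda–Grubbs catalyst, CH2Cl2, 40 °C) then comes back to the route at 15.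

Step 6. On Pd/C the γ-oxygenated enones can lose the allylic C–O bond or isomerise to 1,4-diketones once N–O is cleaved, liberated aniline can undergo reductive amination with the ketone, and 16 can cyclise early to the thermodynamic spiroketal mixture. The fallback separates the two reductions and sets out from 15. Homogeneous hydrogenation with RhCl(PPh3)3 and H2 in benzene/EtOH saturates the three C=C bonds while both oxygens stay capped as anilinooxy groups, giving (3R)-3-[(7R,13R)-7,13-bis(anilinooxy)-10-oxotetradecyl]-5,7-dimethoxy-2-benzofuran-1(3H)-one F3. The N–O bonds of F3 are then cleaved without hydrogen gas by SmI2 in THF at 0 °C, which comes back to the route at 16.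

**Further compounds**
F1 | step 5 | (2R)-2-(anilinooxy)hept-6-enal | C=CCCC[C@@H](ONc1ccccc1)C=O
F2 | step 5 | (2R,3E,6E,8R)-2,8-bis(anilinooxy)trideca-3,6,12-trien-5-one | C[C@@H](ONc1ccccc1)/C=C/C(=O)/C=C/[C@H](ONc1ccccc1)CCCC=C
F3 | step 6 | (3R)-3-[(7R,13R)-7,13-bis(anilinooxy)-10-oxotetradecyl]-5,7-dimethoxy-2-benzofuran-1(3H)-one | COc1cc(OC)c2c(c1)[C@@H](CCCCCC[C@@H](ONc3ccccc3)CCC(=O)CC[C@@H](C)ONc4ccccc4)OC2=O
F4 | step 7 | (3R)-5,7-dimethoxy-3-{6-[(2R,5R,7R)-7-methyl-1,6-dioxaspiro[4.4]nonan-2-yl]hexyl}-2-benzofuran-1(3H)-one | COc1cc(OC)c2c(c1)[C@@H](CCCCCC[C@@H]1CC[C@@]3(CC[C@@H](C)O3)O1)OC2=O
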